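## Retrosynthetic overview

1. The strategy rests on one feature of the 7-oxabicyclo[4.1.0]hept-4-ene core (C1 = quaternary oxirane carbon bearing C7H2O, C2 = OMe, C3 = O-acyl, C4=C5, C6 = oxirane CH, O7). C6 is both allylic to the ring double bond C4=C5 and bonded to the fully substituted, oxygenated C1, so C6 can serve as an allyl sulfonium ylide carbon toward a C1 ketone.
2. Target ⇒ C3/C7 diol ⇒ bis-ether epoxy-cyclohexene ⇒ (C1–C6, then C6–O7) open-chain (Z)-allylic thiolanium salt carrying the C1 ketone. The carbocycle closes first (6-exo-trig) and the oxirane second (3-exo-tet), in one flask.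
3. Salt ⇒ (Z)-allylic bromide ⇒ Z-enoate (C4=C5 by Still–Gennari olefination) ⇒ C1 ketone from a Weinreb amide and PMBOCH2Li (C1–C7 bond) ⇒ mono-O-methyl diethyl D-tartrate, whose carbons become C1–C4 and whose stereocentres become C2 and C3.

Key step: step 13

Remarks on the chemistry:
- Atom labels C1–C7 are those of the overview and are used for every intermediate; ring compounds are named with these locants.
- The C3 silyl group is triethylsilyl, because a primary TES ether can be oxidised directly to the aldehyde (step 7).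
- An enoate cannot be reduced selectively beside the C1 ketone. iBu2AlH is therefore allowed to reduce both (step 9), and C1 is re-oxidised once the allylic bromide is in place (steps 10 and 11).
- Assumption: tributyl(iodomethyl)stannane is a purchasable reagent.

## Route

Step 1
Reactants: 1 diethyl D-tartrate
Product: 3 diethyl (2S,3S)-2-hydroxy-3-methoxybutanedioate, via stannylene acetal 2 (not isolated)
Conditions: Bu2SnO, toluene, reflux (Dean–Stark); then MeI, CsF, DMF, rt
Reagents that add atoms: iodomethane CI; dibutyltin oxide CCCC[Sn](=O)CCCC (its atoms stay only in intermediate 2)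
Why: Stannylene-acetal-mediated mono-O-alkylation: the C2-symmetric diol is alkylated once by MeI under fluoride activation while the second oxygen stays tin-bound, so one monomethyl ether should result without touching either stereocentre.

Step 2
Reactants: 3 diethyl (2S,3S)-2-hydroxy-3-methoxybutanedioate
Product: 4 ethyl (2S,3R)-3,4-dihydroxy-2-methoxybutanoate
Conditions: BH3·SMe2 (1.05 equiv), NaBH4 (5 mol%), THF, 0 °C to rt; MeOH
Reagents that add atoms: none
Why: Hydroxyl-directed borane reduction of an α-hydroxy ester: the free C3 hydroxyl binds boron and delivers hydride through a five-membered chelate only to the neighbouring ester (C4), leaving the ester next to the methoxy group (C1) intact.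

Step 3
Reactants: 4 ethyl (2S,3R)-3,4-dihydroxy-2-methoxybutanoate
Product: 5 ethyl (2S,3R)-2-methoxy-3,4-bis[(triethylsilyl)oxy]butanoate
Conditions: Et3SiCl (2.4 equiv), imidazole, DMAP (cat.), CH2Cl2, 0 °C to rt
Reagents that add atoms: chlorotriethylsilane CC[Si](Cl)(CC)CC
Why: Standard silylation of both hydroxyls, carried out on the crude diol so that γ-lactonisation onto the C1 ester has no time to occur.

Step 4
Reactants: 5 ethyl (2S,3R)-2-methoxy-3,4-bis[(triethylsilyl)oxy]butanoate
Product: 6 (2S,3R)-N,2-dimethoxy-N-methyl-3,4-bis[(triethylsilyl)oxy]butanamide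
Conditions: MeNHOMe·HCl, iPrMgCl, THF, −20 to 0 °C
Reagents that add atoms: N,O-dimethylhydroxylamine hydrochloride CNOC.Cl
Why: Direct ester-to-Weinreb-amide aminolysis by the chloromagnesium amide of MeNHOMe, a nucleophile too weakly basic to epimerise the α-methoxy centre C2.

Step 5
Reactants: 7 4-methoxybenzyl alcohol; 8 tributyl(iodomethyl)stannane
Product: 9 tributyl{[(4-methoxyphenyl)methoxy]methyl}stannane
Conditions: NaH, THF/DMF, 0 °C; then 8, rt
Reagents that add atoms: none
Why: Williamson etherification of the sodium alkoxide of 7 with the primary iodide 8, the usual access to α-alkoxymethylstannanes.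

Step 6
Reactants: 6 (2S,3R)-N,2-dimethoxy-N-methyl-3,4-bis[(triethylsilyl)oxy]butanamide; 9 tributyl{[(4-methoxyphenyl)methoxy]methyl}stannane
Product: 11 (3S,4R)-3-methoxy-1-[(4-methoxyphenyl)methoxy]-4,5-bis[(triethylsilyl)oxy]pentan-2-one, via alkoxymethyllithium 10 (not isolated)
Conditions: 9, n-BuLi, THF, −78 °C; then 6, −78 °C; aq. NH4Cl
Reagents that add atoms: n-butyllithium [Li]CCCC (lithium only in intermediate 10)
Why: Tin–lithium exchange gives the α-alkoxymethyllithium 10, which acylates once on the Weinreb amide because the N,O-chelated tetrahedral adduct persists until the quench, forming the C1–C7 bond and the C1 ketone.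

Step 7
Reactants: 11 (3S,4R)-3-methoxy-1-[(4-methoxyphenyl)methoxy]-4,5-bis[(triethylsilyl)oxy]pentan-2-one
Product: 12 (2S,3S)-3-methoxy-5-[(4-methoxyphenyl)methoxy]-4-oxo-2-[(triethylsilyl)oxy]pentanal
Conditions: (COCl)2, DMSO, CH2Cl2, −78 to −30 °C; then Et3N, −78 to 0 °C
Reagents that add atoms: none
Why: Swern oxidation applied directly to the silyl ether: chlorodimethylsulfonium chloride cleaves the unhindered primary TES ether to the alkoxysulfonium salt, which collapses to the C4 aldehyde on adding base, while the secondary TES ether and the PMB ether should stay.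

Step 8
Reactants: 12 (2S,3S)-3-methoxy-5-[(4-methoxyphenyl)methoxy]-4-oxo-2-[(triethylsilyl)oxy]pentanal
Product: 13 methyl (2Z,4R,5S)-5-methoxy-7-[(4-methoxyphenyl)methoxy]-6-oxo-4-[(triethylsilyl)oxy]hept-2-enoate
Conditions: (CF3CH2O)2P(O)CH2CO2Me, KN(SiMe3)2, 18-crown-6, THF, −78 °C
Reagents that add atoms: methyl bis(2,2,2-trifluoroethyl)phosphonoacetate COC(=O)CP(=O)(OCC(F)(F)F)OCC(F)(F)F
Why: Still–Gennari olefination: the electron-poor phosphonate under dissociating conditions eliminates fast and irreversibly from the syn adduct and so should give the Z-enoate (C4=C5), the aldehyde reacting far faster than the hindered ketone.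

Step 9
Reactants: 13 methyl (2Z,4R,5S)-5-methoxy-7-[(4-methoxyphenyl)methoxy]-6-oxo-4-[(triethylsilyl)oxy]hept-2-enoate
Product: 14 (2Z,4R,5R)-5-methoxy-7-[(4-methoxyphenyl)methoxy]-4-[(triethylsilyl)oxy]hept-2-ene-1,6-diol (mixture of epimers at the C1 carbinol)
Conditions: iBu2AlH (4.5 equiv), CH2Cl2, −78 °C; aq. potassium sodium tartrate
Reagents that add atoms: none
Why: iBu2AlH reduces the enoate 1,2 to the Z-allylic alcohol with retention of alkene geometry; the C1 ketone is knowingly reduced as well, and its epimer mixture is of no consequence because C1 is re-oxidised in step 11.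

Step 10
Reactants: 14 (2Z,4R,5R)-5-methoxy-7-[(4-methoxyphenyl)methoxy]-4-[(triethylsilyl)oxy]hept-2-ene-1,6-diol
Product: 15 (3R,4R,5Z)-7-bromo-3-methoxy-1-[(4-methoxyphenyl)methoxy]-4-[(triethylsilyl)oxy]hept-5-en-2-ol (mixture of epimers at the C1 carbinol)
Conditions: NBS, Me2S, CH2Cl2, −20 to 0 °C
Reagents that add atoms: N-bromosuccinimide O=C1CCC(=O)N1Br
Why: Corey–Kim bromination: the bromodimethylsulfonium reagent turns the primary allylic alcohol into the bromide by SN2 displacement of its alkoxysulfonium salt, whereas the hindered saturated secondary alcohol only forms an alkoxysulfonium salt that returns the alcohol on work-up.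

Step 11
Reactants: 15 (3R,4R,5Z)-7-bromo-3-methoxy-1-[(4-methoxyphenyl)methoxy]-4-[(triethylsilyl)oxy]hept-5-en-2-ol
Product: 16 (3S,4R,5Z)-7-bromo-3-methoxy-1-[(4-methoxyphenyl)methoxy]-4-[(triethylsilyl)oxy]hept-5-en-2-one
Conditions: Dess–Martin periodinane, NaHCO3, CH2Cl2, 0 °C to rt
Reagents that add atoms: none
Why: Dess–Martin oxidation of the secondary alcohol under buffered conditions restores the C1 ketone; the allylic bromide, silyl ether and PMB ether are inert to it and both carbinol epimers converge on one ketone.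

Step 12
Reactants: 16 (3S,4R,5Z)-7-bromo-3-methoxy-1-[(4-methoxyphenyl)methoxy]-4-[(triethylsilyl)oxy]hept-5-en-2-one; 17 tetrahydrothiophene
Product: 18 1-[(2Z,4R,5S)-5-methoxy-7-[(4-methoxyphenyl)methoxy]-6-oxo-4-[(triethylsilyl)oxy]hept-2-en-1-yl]thiolan-1-ium bromide
Conditions: 17 (5 equiv), acetone, rt, dark
Reagents that add atoms: none
Why: SN2 S-alkylation of the sulfide by the primary allylic bromide at C6 should give the sulfonium salt with the Z geometry retained; no base is present, so no ylide forms yet.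

Step 13
Reactants: 18 1-[(2Z,4R,5S)-5-methoxy-7-[(4-methoxyphenyl)methoxy]-6-oxo-4-[(triethylsilyl)oxy]hept-2-en-1-yl]thiolan-1-ium bromide
Product: 21 (1R,2S,3R,6R)-2-methoxy-1-{[(4-methoxyphenyl)methoxy]methyl}-3-[(triethylsilyl)oxy]-7-oxabicyclo[4.1.0]hept-4-ene, via sulfonium ylide 19 (not isolated), via betaine 20 (not isolated)
Conditions: Cs2CO3 (2 equiv), MeCN (0.01 M), 0 °C to rt
Reagents that add atoms: none
Why: Cs2CO3 removes the C6–H next to sulfur (the most acidic C–H, flanked by S+ and the C4=C5 double bond) to give allyl ylide 19, whose C6 adds to the C1 ketone and closes the carbocycle in a 6-exo-trig mode, after which the alkoxide of betaine 20 expels tetrahydrothiophene from C6 with inversion in a 3-exo-tet closure of the oxirane. The closest known reaction type is the Corey–Chaykovsky epoxidation in its intramolecular form (sulfonium-ylide epoxy-annulation), combined with vinyl-oxirane formation from allyl sulfonium ylides and carbonyl compounds. C1 and C6 are the new stereocentres, and both are controlled by the C2 and C3 stereocentres of the tether through a half-chair transition state in which C2-OMe, C3-OSiEt3 and C7H2OPMB are (pseudo)equatorial, which places the C1 oxyanion axial on the face of the C2 methoxy group. Only a betaine with anti-periplanar (trans-diaxial) O− and S+ can close, so the oxirane oxygen is expected syn to C2-OMe and anti to C3-OSiEt3, while cis-betaines cannot reach that geometry and should revert to ylide and ketone. The step needs ylide formation to outrun enolisation of the ketone toward C2 (which would expel the C3 silyloxy group); the higher acidity of the sulfonium α-C–H under a mild carbonate base and the use of ether instead of ester protecting groups are there to secure this. It also needs C6 and not C4 of the allyl ylide to attack, which the Z geometry of C4=C5 enforces, since only C6 can reach C1 through an unstrained six-membered ring.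

Step 14
Reactants: 21 (1R,2S,3R,6R)-2-methoxy-1-{[(4-methoxyphenyl)methoxy]methyl}-3-[(triethylsilyl)oxy]-7-oxabicyclo[4.1.0]hept-4-ene
Product: 22 {(1R,2S,3R,6R)-2-methoxy-3-[(triethylsilyl)oxy]-7-oxabicyclo[4.1.0]hept-4-en-1-yl}methanol
Conditions: DDQ, CH2Cl2/pH 7 buffer (NaH2PO4/Na2HPO4) 10:1, 0 °C
Reagents that add atoms: none
Why: Oxidative PMB cleavage by DDQ (hydride abstraction at the electron-rich benzylic position, then hydrolysis of the oxocarbenium ion) under buffered conditions that should spare the vinyl oxirane and the TES ether.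

Step 15
Reactants: 22 {(1R,2S,3R,6R)-2-methoxy-3-[(triethylsilyl)oxy]-7-oxabicyclo[4.1.0]hept-4-en-1-yl}methanol
Product: 23 (1R,2S,3R,6R)-1-(hydroxymethyl)-2-methoxy-7-oxabicyclo[4.1.0]hept-4-en-3-ol
Conditions: Bu4NF, AcOH (1:1), THF, 0 °C
Reagents that add atoms: none
Why: Fluoride-mediated desilylation; buffering with AcOH keeps the medium non-basic so that the C7 hydroxyl cannot start a Payne rearrangement of the 2,3-epoxy alcohol.

Step 16
Reactants: 23 (1R,2S,3R,6R)-1-(hydroxymethyl)-2-methoxy-7-oxabicyclo[4.1.0]hept-4-en-3-ol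
Product: 24 [(1R,2S,3R,6R)-3-(benzoyloxy)-2-methoxy-7-oxabicyclo[4.1.0]hept-4-en-1-yl]methyl benzoate (target)
Conditions: BzCl (3 equiv), pyridine, DMAP (cat.), CH2Cl2, 0 °C to rt
Reagents that add atoms: benzoyl chloride O=C(Cl)c1ccccc1
Why: DMAP-catalysed acylation of the primary C7 and the secondary allylic C3 hydroxyls; no stereocentre is touched and no selectivity between the two hydroxyls is required.

## Compound list

1 | diethyl D-tartrate, diethyl (2S,3S)-2,3-dihydroxybutanedioate | CCOC(=O)[C@@H](O)[C@H](O)C(=O)OCC | starting material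
2 | diethyl (4S,5S)-2,2-dibutyl-1,3,2-dioxastannolane-4,5-dicarboxylate (stannylene acetal, formed in the flask) | CCCC[Sn]1(CCCC)O[C@H](C(=O)OCC)[C@@H](C(=O)OCC)O1 | intermediate
3 | diethyl (2S,3S)-2-hydroxy-3-methoxybutanedioate | CCOC(=O)[C@@H](OC)[C@H](O)C(=O)OCC | intermediate
4 | ethyl (2S,3R)-3,4-dihydroxy-2-methoxybutanoate | CCOC(=O)[C@@H](OC)[C@H](O)CO | intermediate
5 | ethyl (2S,3R)-2-methoxy-3,4-bis[(triethylsilyl)oxy]butanoate | CCOC(=O)[C@@H](OC)[C@H](O[Si](CC)(CC)CC)CO[Si](CC)(CC)CC | intermediate
6 | (2S,3R)-N,2-dimethoxy-N-methyl-3,4-bis[(triethylsilyl)oxy]butanamide | CON(C)C(=O)[C@@H](OC)[C@H](O[Si](CC)(CC)CC)CO[Si](CC)(CC)CC | intermediate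
7 | 4-methoxybenzyl alcohol | COc1ccc(CO)cc1 | starting material
8 | tributyl(iodomethyl)stannane | CCCC[Sn](CCCC)(CCCC)CI | starting material
9 | tributyl{[(4-methoxyphenyl)methoxy]methyl}stannane | CCCC[Sn](CCCC)(CCCC)COCc1ccc(OC)cc1 | intermediate
10 | {[(4-methoxyphenyl)methoxy]methyl}lithium (formed in the flask) | [Li]COCc1ccc(OC)cc1 | intermediate
11 | (3S,4R)-3-methoxy-1-[(4-methoxyphenyl)methoxy]-4,5-bis[(triethylsilyl)oxy]pentan-2-one | COc1ccc(COCC(=O)[C@@H](OC)[C@H](O[Si](CC)(CC)CC)CO[Si](CC)(CC)CC)cc1 | intermediate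
12 | (2S,3S)-3-methoxy-5-[(4-methoxyphenyl)methoxy]-4-oxo-2-[(triethylsilyl)oxy]pentanal | COc1ccc(COCC(=O)[C@@H](OC)[C@H](O[Si](CC)(CC)CC)C=O)cc1 | intermediate
13 | methyl (2Z,4R,5S)-5-methoxy-7-[(4-methoxyphenyl)methoxy]-6-oxo-4-[(triethylsilyl)oxy]hept-2-enoate | COc1ccc(COCC(=O)[C@@H](OC)[C@H](O[Si](CC)(CC)CC)/C=C\C(=O)OC)cc1 | intermediate
14 | (2Z,4R,5R)-5-methoxy-7-[(4-methoxyphenyl)methoxy]-4-[(triethylsilyl)oxy]hept-2-ene-1,6-diol (both epimers at the C1 carbinol) | COc1ccc(COCC(O)[C@@H](OC)[C@H](O[Si](CC)(CC)CC)/C=C\CO)cc1 | intermediate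
15 | (3R,4R,5Z)-7-bromo-3-methoxy-1-[(4-methoxyphenyl)methoxy]-4-[(triethylsilyl)oxy]hept-5-en-2-ol (both epimers at the C1 carbinol) | COc1ccc(COCC(O)[C@@H](OC)[C@H](O[Si](CC)(CC)CC)/C=C\CBr)cc1 | intermediate
16 | (3S,4R,5Z)-7-bromo-3-methoxy-1-[(4-methoxyphenyl)methoxy]-4-[(triethylsilyl)oxy]hept-5-en-2-one | COc1ccc(COCC(=O)[C@@H](OC)[C@H](O[Si](CC)(CC)CC)/C=C\CBr)cc1 | intermediate
17 | tetrahydrothiophene | C1CCSC1 | starting material
18 | 1-[(2Z,4R,5S)-5-methoxy-7-[(4-methoxyphenyl)methoxy]-6-oxo-4-[(triethylsilyl)oxy]hept-2-en-1-yl]thiolan-1-ium bromide | COc1ccc(COCC(=O)[C@@H](OC)[C@H](O[Si](CC)(CC)CC)/C=C\C[S+]2CCCC2)cc1.[Br-] | intermediate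
19 | allyl sulfonium ylide of 18, carbanion at C6 (formed in the flask) | COc1ccc(COCC(=O)[C@@H](OC)[C@H](O[Si](CC)(CC)CC)/C=C\[CH-][S+]2CCCC2)cc1 | intermediate
20 | betaine: cyclohex-4-ene with axial C1 oxide syn to C2-OMe and C6 thiolanium anti to it (formed in the flask) | CO[C@H]1[C@H](O[Si](CC)(CC)CC)C=C[C@H]([S+]2CCCC2)[C@]1([O-])COCc1ccc(OC)cc1 | intermediate
21 | (1R,2S,3R,6R)-2-methoxy-1-{[(4-methoxyphenyl)methoxy]methyl}-3-[(triethylsilyl)oxy]-7-oxabicyclo[4.1.0]hept-4-ene | CO[C@H]1[C@H](O[Si](CC)(CC)CC)C=C[C@H]2O[C@]21COCc1ccc(OC)cc1 | intermediate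
22 | {(1R,2S,3R,6R)-2-methoxy-3-[(triethylsilyl)oxy]-7-oxabicyclo[4.1.0]hept-4-en-1-yl}methanol | CO[C@H]1[C@H](O[Si](CC)(CC)CC)C=C[C@H]2O[C@]21CO | intermediate
23 | (1R,2S,3R,6R)-1-(hydroxymethyl)-2-methoxy-7-oxabicyclo[4.1.0]hept-4-en-3-ol | CO[C@H]1[C@H](O)C=C[C@H]2O[C@]21CO | intermediate
24 | [(1R,2S,3R,6R)-3-(benzoyloxy)-2-methoxy-7-oxabicyclo[4.1.0]hept-4-en-1-yl]methyl benzoate | CO[C@H]1[C@H](OC(=O)c2ccccc2)C=C[C@H]2O[C@]21COC(=O)c1ccccc1 | target

## Step count and risks

Total: 16 steps. Longest linear sequence: 15 steps (steps 1–4 and 6–16 from diethyl D-tartrate); step 5 is a one-step side branch.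

Steps most likely to fail:

1. Step 13 (key step). The ylide may be lost before it adds, by proton shift to a ring α-carbon of the thiolanium followed by [2,3]-sigmatropic shift. Ketone enolisation may lead to β-elimination of the C3 silyloxy group or to C-alkylation by the sulfonium. The allyl ylide may lose its Z geometry and then cannot cyclise. Betaine closure may also place the oxirane anti to C2-OMe. Fallback (olefination first, reagent-controlled epoxidation second), setting out from bromo ketone 16: DDQ in buffered CH2Cl2 removes the PMB group before any diene exists and gives the α-hydroxy ketone F1. PPh3 in MeCN converts it into the allylic phosphonium bromide F2. KOtBu (2.2 equiv, THF, −78 to 0 °C) forms the alkoxide and the allylic phosphorus ylide, and intramolecular Wittig olefination at C1 closes the carbocycle as the cyclohexa-1,3-diene (C1=C6 and C4=C5), the dienol F3. Sharpless asymmetric epoxidation of F3 (Ti(OiPr)4, diethyl D-(−)-tartrate, tBuOOH, 4 Å molecular sieves, CH2Cl2, −20 °C) is directed by the C7 hydroxyl to C1=C6 only. The D-tartrate ligand is the one the Sharpless mnemonic assigns to the face syn to C2-OMe, so this should give epoxy alcohol 22, where the route is rejoined at step 15.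

2. Step 7. The 2,3-dialkoxy-4-oxo aldehyde may epimerise at C3 or undergo β-elimination under the amine base and again under the phosphonate anion of step 8. Fallback (olefination before the ketone exists), setting out from Weinreb amide 6: the same oxidation gives the much less acidic aldehyde amide F4. Still–Gennari olefination gives the Z-enoate amide F5. iBu2AlH at −78 °C reduces the enoate to the allylic alcohol and the Weinreb amide to the aldehyde (released on work-up), giving the hydroxy aldehyde F6. Excess lithium reagent 10 (from 9) then adds to the aldehyde to give diol 14, where the route is rejoined at step 10.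

3. Step 10. Chemoselectivity between the primary allylic and the secondary hydroxyl may be lost, the C1 hydroxyl may attack the new allylic bromide to form a seven-membered ether, or allylic transposition and Z-to-E scrambling may occur. Fallback (no diol, ketone never reduced), setting out from keto aldehyde 12: Stork–Zhao olefination (Ph3P=CHI from [Ph3PCH2I]I and NaN(SiMe3)2, THF/DMPU, −78 °C) gives the Z-vinyl iodide F7. Stille coupling with Bu3SnCH2OH (Pd(PPh3)4, dioxane, 80 °C) gives the Z-allylic alcohol F8 with the ketone intact. Appel bromination (CBr4, PPh3, CH2Cl2, 0 °C) then gives bromo ketone 16, where the route is rejoined at step 12.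

## Further compounds

F1 | step 13 | (3S,4R,5Z)-7-bromo-1-hydroxy-3-methoxy-4-[(triethylsilyl)oxy]hept-5-en-2-one | OCC(=O)[C@@H](OC)[C@H](O[Si](CC)(CC)CC)/C=C\CBr
F2 | step 13 | [(2Z,4R,5S)-7-hydroxy-5-methoxy-6-oxo-4-[(triethylsilyl)oxy]hept-2-en-1-yl]triphenylphosphonium bromide | OCC(=O)[C@@H](OC)[C@H](O[Si](CC)(CC)CC)/C=C\C[P+](c1ccccc1)(c1ccccc1)c1ccccc1.[Br-]
F3 | step 13 | [(5R,6R)-6-methoxy-5-[(triethylsilyl)oxy]cyclohexa-1,3-dien-1-yl]methanol | CO[C@H]1[C@H](O[Si](CC)(CC)CC)C=CC=C1CO
F4 | step 7 | (2S,3S)-N,2-dimethoxy-N-methyl-4-oxo-3-[(triethylsilyl)oxy]butanamide | CON(C)C(=O)[C@@H](OC)[C@H](O[Si](CC)(CC)CC)C=O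
F5 | step 7 | methyl (2Z,4R,5S)-5-methoxy-6-[methoxy(methyl)amino]-6-oxo-4-[(triethylsilyl)oxy]hex-2-enoate | CON(C)C(=O)[C@@H](OC)[C@H](O[Si](CC)(CC)CC)/C=C\C(=O)OC
F6 | step 7 | (2S,3R,4Z)-6-hydroxy-2-methoxy-3-[(triethylsilyl)oxy]hex-4-enal | O=C[C@@H](OC)[C@H](O[Si](CC)(CC)CC)/C=C\CO
F7 | step 10 | (3S,4R,5Z)-6-iodo-3-methoxy-1-[(4-methoxyphenyl)methoxy]-4-[(triethylsilyl)oxy]hex-5-en-2-one | COc1ccc(COCC(=O)[C@@H](OC)[C@H](O[Si](CC)(CC)CC)/C=C\I)cc1
F8 | step 10 | (3S,4R,5Z)-7-hydroxy-3-methoxy-1-[(4-methoxyphenyl)methoxy]-4-[(triethylsilyl)oxy]hept-5-en-2-one | COc1ccc(COCC(=O)[C@@H](OC)[C@H](O[Si](CC)(CC)CC)/C=C\CO)cc1
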